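**Retrosynthetic overview**

1. The target is a dimer of two 2,3-trans flavan units: an upper 3,4-trans 4-arylflavan-3-ol (rings A, C, B) joined from C-4 to C-6 of a lower 3,4-cis flavan-3,4-diol (rings D, F, E). The last step removes five aryl silyl ethers.
2. Key disconnection: pyran ring F is cut at O-1–C-2 and C-4a–C-4. The enabling feature is that ring D is a resorcinol ring whose oxygen O-1 and ortho carbon C-4a (para to the C-7 oxygen) form a 1,3-O,C-dinucleophile, while C-2, C-3 and C-4 of ring F carry aryl, OH and OH, the pattern of a trans-3-arylglycidaldehyde (benzylic epoxide carbon = C-2, aldehyde carbon = C-4).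
3. The interflavanyl bond C-4 (ring C) to C-6 (ring D) is made before ring F exists, by Friedel–Crafts reaction of the C-4 cation of the upper flavan-3,4-diol with resorcinol.
4. Ring C is made first, by the same [3+3] annulation of 3-silyloxyphenol with the same epoxy aldehyde. Order of ring formation: C, then F; all four benzene rings are bought.
5. The single C3 building block, a (2R,3S)-epoxy aldehyde, comes from 3,4-dihydroxybenzaldehyde by silylation, Wittig homologation and organocatalytic epoxidation, and supplies C-2 to C-4 of both units.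

Key step: step 6

Remark: TBS = tert-butyldimethylsilyl; 3-(TBSO)phenol is taken as a commercial compound.
Remark: the catalyst enantiomer in step 3 is assigned from the steric shielding model of diarylprolinol silyl ether iminium ions (peroxide adds anti to the diarylmethyl group); the configuration of the epoxide would be confirmed by reduction to the glycidol before use.

**Step 1**
Reactants: 1 3,4-dihydroxybenzaldehyde; 2 tert-butyldimethylsilyl chloride
Product: 3 3,4-bis(tert-butyldimethylsilyloxy)benzaldehyde
Conditions: TBSCl (2.4 equiv), imidazole (5 equiv), DMF, 0 °C → rt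
Reagents that add atoms: tert-butyldimethylsilyl chloride (2), CC(C)(C)[Si](C)(C)Cl
Why: Standard silylation of phenols with a silyl chloride and imidazole; the aldehyde is untouched.

**Step 2**
Reactants: 3 3,4-bis(TBSO)benzaldehyde; 4 (triphenylphosphoranylidene)acetaldehyde
Product: 5 (E)-3-[3,4-bis(TBSO)phenyl]prop-2-enal
Conditions: Ph3P=CHCHO (1.15 equiv), toluene, 80 °C
Reagents that add atoms: (triphenylphosphoranylidene)acetaldehyde (4), O=CC=P(c1ccccc1)(c1ccccc1)c1ccccc1
Why: Wittig two-carbon homologation with a stabilized ylide, which should give the E-enal; the slight excess of ylide limits a second homologation.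

**Step 3**
Reactants: 5 (E)-3-[3,4-bis(TBSO)phenyl]prop-2-enal; 6 hydrogen peroxide
Product: 7 (2R,3S)-3-[3,4-bis(TBSO)phenyl]oxirane-2-carbaldehyde (trans-epoxide)
Conditions: (R)-2-{bis[3,5-bis(trifluoromethyl)phenyl](trimethylsilyloxy)methyl}pyrrolidine (10 mol %), 35% aq. H2O2 (1.3 equiv), CH2Cl2, rt; short silica pad, used at once
Reagents that add atoms: hydrogen peroxide (6), OO
Why: Iminium–enamine organocatalytic epoxidation of an enal (asymmetric Weitz–Scheffer type): the diarylmethyl group of the (R)-catalyst shields the Si face at C-3 of the E-iminium ion, peroxide adds to the Re face to set (3S), and the enamine closes the trans-epoxide to set (2R).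

**Step 4**
Reactants: 8 3-(TBSO)phenol; 7 (2R,3S)-epoxy aldehyde
Product: 10 (2R,3S,4S)-2-[3,4-bis(TBSO)phenyl]-7-(TBSO)chromane-3,4-diol (2,3-trans-3,4-cis), via titanium epoxy alkoxide 9 (not isolated)
Conditions: 8, Ti(OiPr)4 (1.05 equiv), toluene, rt, then evaporation of iPrOH; 7 (1.0 equiv), CH2Cl2, −20 °C → rt; aq. KNaC4H4O6 work-up
Reagents that add atoms: none
Why: Proposed new method: the titanium phenoxide of 8 should bind the aldehyde and deliver it to its free ortho carbon para to the silyloxy group (not the flanked carbon between the two oxygens) through a six-membered transition state, as in the known ortho-specific hydroxyalkylation of titanium and magnesium phenoxides with α-oxygenated aldehydes; the resulting titanium 2,3-epoxy alkoxide 9 is then activated at its distal benzylic carbon as in the known Ti(OiPr)4-mediated C-3 opening of 2,3-epoxy alcohols, so the phenoxide oxygen closes the pyran ring 6-endo with inversion, which gives the 2,3-trans ring with C-3 taken from the epoxide; the C-4 configuration (expected 3,4-cis from Felkin–Anh addition) is of no consequence because C-4 is planarized in step 5.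

**Step 5**
Reactants: 10 (2R,3S,4S)-flavan-3,4-diol tris-TBS ether; 11 resorcinol
Product: 12 (2R,3S,4R)-2-[3,4-bis(TBSO)phenyl]-7-(TBSO)-4-(2,4-dihydroxyphenyl)chroman-3-ol (2,3-trans-3,4-trans)
Conditions: resorcinol (8 equiv), BF3·OEt2 (0.3 equiv), THF–CH2Cl2, −20 → 0 °C
Reagents that add atoms: resorcinol (11), Oc1cccc(O)c1
Why: Friedel–Crafts alkylation through the C-4 benzylic cation stabilized by the para C-7 oxygen, the classical condensation of flavan-3,4-diols with resorcinol: C-4 of resorcinol should add to the half-chair cation anti to the C-3 hydroxyl to give the all-equatorial 3,4-trans product, and the excess of resorcinol suppresses self-condensation and double alkylation.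

**Step 6**
Reactants: 12 (2R,3S,4R)-4-(2,4-dihydroxyphenyl)flavan-3-ol tris-TBS ether; 7 (2R,3S)-epoxy aldehyde
Product: 14 (2R,3S,4S)-2-[3,4-bis(TBSO)phenyl]-6-{(2R,3S,4R)-2-[3,4-bis(TBSO)phenyl]-3-hydroxy-7-(TBSO)chroman-4-yl}chromane-3,4,7-triol, via titanium epoxy alkoxide 13 (not isolated)
Conditions: 12, Ti(OiPr)4 (2.2 equiv), toluene, rt, then evaporation of iPrOH; 7 (1.2 equiv), CH2Cl2, −20 °C → rt; aq. KNaC4H4O6 work-up at pH 7
Reagents that add atoms: none
Why: Proposed new method: the titanium phenoxide at O-4′ of the resorcinol ring of 12 should bind the aldehyde of 7 and deliver it through a six-membered transition state to the ortho carbon C-5′ (para to O-2′), forming the C-4a–C-4 bond and the titanium 2,3-epoxy alkoxide 13, whose distal benzylic epoxide carbon is then attacked by the same phenoxide oxygen to form the O-1–C-2 bond. The closest known reaction types are the ortho-specific hydroxyalkylation of titanium and magnesium phenoxides with α-oxygenated aldehydes, the Ti(OiPr)4-mediated C-3-selective opening of 2,3-epoxy alcohols, and the cyclization of 2-hydroxyaryl-substituted benzylic epoxides to flavan-3-ols; their union in one flask with an epoxy aldehyde is the new element. Ring F is closed in the 6-endo-tet mode by anti opening of the epoxide at the benzylic carbon, favoured over 5-exo attack at C-3 by the aryl group, by the electron-withdrawing carbinol next to C-3 and by the titanium chelate. C-3 comes unchanged from C-2 of the epoxide (set in step 3); C-2 is formed with inversion so that the trans-epoxide gives the 2,3-trans ring (an ion-pair pathway would also end in the diequatorial trans isomer); C-4 is set in the C–C bond formation by Felkin–Anh (Cornforth) addition to the non-chelated aldehyde anti to the epoxide C–O bond, which gives the erythro carbinol and hence the 3,4-cis diol. The step needs regioselectivity for C-5′/O-4′ over C-3′/O-2′, secured by the crowding of C-3′ between two titanated oxygens and of O-2′ by the neighbouring flavanyl group, and chemoselectivity among the phenols, secured by the silyl ethers on every other phenol; the upper 3-OH is only a spectator alkoxide.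

**Step 7**
Reactants: 14 penta-TBS ether
Product: 15 (2R,3S,4S)-2-(3,4-dihydroxyphenyl)-6-[(2R,3S,4R)-2-(3,4-dihydroxyphenyl)-3,7-dihydroxychroman-4-yl]chromane-3,4,7-triol (target)
Conditions: Bu4NF (6 equiv), AcOH (6 equiv), THF, 0 °C; Sephadex LH-20 (EtOH)
Reagents that add atoms: none
Why: Fluoride-mediated cleavage of aryl silyl ethers, buffered with acetic acid so that neither the catechols (base) nor the ionizable C-4 benzylic alcohol of ring F (acid) is endangered; no stereocentre is touched.

**Compound list**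

1 | 3,4-dihydroxybenzaldehyde | O=Cc1ccc(O)c(O)c1 | starting material
2 | tert-butyldimethylsilyl chloride | CC(C)(C)[Si](C)(C)Cl | starting material
3 | 3,4-bis(tert-butyldimethylsilyloxy)benzaldehyde | O=Cc1ccc(O[Si](C)(C)C(C)(C)C)c(O[Si](C)(C)C(C)(C)C)c1 | intermediate
4 | (triphenylphosphoranylidene)acetaldehyde | O=CC=P(c1ccccc1)(c1ccccc1)c1ccccc1 | starting material
5 | (E)-3-[3,4-bis(TBSO)phenyl]prop-2-enal | O=C/C=C/c1ccc(O[Si](C)(C)C(C)(C)C)c(O[Si](C)(C)C(C)(C)C)c1 | intermediate
6 | hydrogen peroxide | OO | starting material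
7 | (2R,3S)-3-[3,4-bis(TBSO)phenyl]oxirane-2-carbaldehyde | O=C[C@@H]1O[C@H]1c1ccc(O[Si](C)(C)C(C)(C)C)c(O[Si](C)(C)C(C)(C)C)c1 | intermediate
8 | 3-(tert-butyldimethylsilyloxy)phenol | Oc1cccc(O[Si](C)(C)C(C)(C)C)c1 | starting material
9 | (S)-[2-hydroxy-4-(TBSO)phenyl]{(2S,3S)-3-[3,4-bis(TBSO)phenyl]oxiran-2-yl}methanol, erythro, present as its titanium alkoxide (not isolated) | Oc1cc(O[Si](C)(C)C(C)(C)C)ccc1[C@H](O)[C@@H]1O[C@H]1c1ccc(O[Si](C)(C)C(C)(C)C)c(O[Si](C)(C)C(C)(C)C)c1 | intermediate
10 | (2R,3S,4S)-2-[3,4-bis(TBSO)phenyl]-7-(TBSO)chromane-3,4-diol | CC(C)(C)[Si](C)(C)Oc1ccc2c(c1)O[C@H](c1ccc(O[Si](C)(C)C(C)(C)C)c(O[Si](C)(C)C(C)(C)C)c1)[C@@H](O)[C@H]2O | intermediate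
11 | resorcinol | Oc1cccc(O)c1 | starting material
12 | (2R,3S,4R)-2-[3,4-bis(TBSO)phenyl]-7-(TBSO)-4-(2,4-dihydroxyphenyl)chroman-3-ol | CC(C)(C)[Si](C)(C)Oc1ccc2c(c1)O[C@H](c1ccc(O[Si](C)(C)C(C)(C)C)c(O[Si](C)(C)C(C)(C)C)c1)[C@@H](O)[C@@H]2c1ccc(O)cc1O | intermediate
13 | 12 carrying at C-5′ of its resorcinol ring the (S)-hydroxy{(2S,3S)-3-[3,4-bis(TBSO)phenyl]oxiran-2-yl}methyl group, erythro, present as its titanium alkoxide (not isolated) | CC(C)(C)[Si](C)(C)Oc1ccc2c(c1)O[C@H](c1ccc(O[Si](C)(C)C(C)(C)C)c(O[Si](C)(C)C(C)(C)C)c1)[C@@H](O)[C@@H]2c1cc([C@H](O)[C@@H]3O[C@H]3c3ccc(O[Si](C)(C)C(C)(C)C)c(O[Si](C)(C)C(C)(C)C)c3)c(O)cc1O | intermediate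
14 | (2R,3S,4S)-2-[3,4-bis(TBSO)phenyl]-6-{(2R,3S,4R)-2-[3,4-bis(TBSO)phenyl]-3-hydroxy-7-(TBSO)chroman-4-yl}chromane-3,4,7-triol | CC(C)(C)[Si](C)(C)Oc1ccc2c(c1)O[C@H](c1ccc(O[Si](C)(C)C(C)(C)C)c(O[Si](C)(C)C(C)(C)C)c1)[C@@H](O)[C@@H]2c1cc2c(cc1O)O[C@H](c1ccc(O[Si](C)(C)C(C)(C)C)c(O[Si](C)(C)C(C)(C)C)c1)[C@@H](O)[C@H]2O | intermediate
15 | (2R,3S,4S)-2-(3,4-dihydroxyphenyl)-6-[(2R,3S,4R)-2-(3,4-dihydroxyphenyl)-3,7-dihydroxychroman-4-yl]chromane-3,4,7-triol | Oc1ccc2c(c1)O[C@H](c1ccc(O)c(O)c1)[C@@H](O)[C@@H]2c1cc2c(cc1O)O[C@H](c1ccc(O)c(O)c1)[C@@H](O)[C@H]2O | target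

**Count**

Total steps: 7. Longest linear sequence: 7 steps (1 → 3 → 5 → 7 → 10 → 12 → 14 → 15; compound 7 is used twice).

**Steps most likely to fail**

Step 6 (Proposed new method). What may go wrong: hydroxyalkylation at C-3′ between the two oxygens instead of C-5′; ionization of the newly formed 7-hydroxy-flavan-4-ol centre under the Lewis acid, with loss of the C-4 configuration or oligomerization; poor facial selectivity in the addition to the aldehyde; arrest at the epoxy alkoxide or 5-exo opening. Fallback by known chemistry, setting out from 12 and enal 5: condensation with PhB(OH)2 and catalytic EtCO2H in toluene at reflux (ortho-hydroxyalkylation through the benzodioxaborin, o-quinone methide formation, oxa-6π electrocyclization) should make the same two bonds and give the flav-3-ene F1 as a mixture of C-2 epimers. Upjohn dihydroxylation (OsO4 cat., N-methylmorpholine N-oxide, acetone–H2O, 0 °C) should then add anti to the 2-aryl group of each epimer and give the 2,3-trans-3,4-cis diols. The (2R,3S,4S) isomer is separated by chromatography from its (2S,3R,4R) diastereomer, and the route is rejoined at 14.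

Step 4 (Proposed new method). What may go wrong: attack at the flanked ortho carbon of the phenol, reduction of the aldehyde by isopropoxide transfer, opening of the epoxide by isopropoxide, or over-reaction of the product at C-4 with a second phenoxide. Fallback by known chemistry, setting out from epoxy aldehyde 7 and commercial 4-bromoresorcinol (Oc1ccc(Br)c(O)c1): selective silylation of the unhindered hydroxyl para to bromine (TBSCl 1.0 equiv, imidazole, CH2Cl2, 0 °C) should give 2-bromo-5-(tert-butyldimethylsilyloxy)phenol F2. Acetalization with ethyl vinyl ether and pyridinium tosylate gives 1-bromo-2-(1-ethoxyethoxy)-4-(tert-butyldimethylsilyloxy)benzene F3. Bromine–lithium exchange (n-BuLi, THF, −78 °C) and addition of the aryllithium to the aldehyde of 7 (faster than epoxide opening, Felkin–Anh sense) gives the ethoxyethyl-protected epoxy carbinol F4. Pyridinium tosylate in wet CH2Cl2 then removes the acetal and the liberated phenol closes the ring 6-endo at the benzylic epoxide carbon, rejoining the route at 10.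

Step 3. What may go wrong: slow iminium formation with the electron-rich enal, solvolytic opening of the para-silyloxybenzylic epoxide in the aqueous peroxide medium, or erosion of enantiomeric purity. Fallback, setting out from enal 5: Luche reduction (NaBH4, CeCl3·7H2O, MeOH, 0 °C) gives (E)-3-[3,4-bis(TBSO)phenyl]prop-2-en-1-ol F5. Sharpless asymmetric epoxidation (Ti(OiPr)4 cat., L-(+)-diethyl tartrate, t-BuOOH, 4 Å sieves, CH2Cl2, −20 °C) gives (2S,3S)-{3-[3,4-bis(TBSO)phenyl]oxiran-2-yl}methanol F6. Dess–Martin oxidation buffered with NaHCO3 then returns to the route at 7.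

**Further compounds**

F1 | step 6 | (2R,3S,4R)-2-[3,4-bis(TBSO)phenyl]-4-{2-[3,4-bis(TBSO)phenyl]-7-hydroxy-2H-chromen-6-yl}-7-(TBSO)chroman-3-ol, both C-2 epimers of the chromene ring | CC(C)(C)[Si](C)(C)Oc1ccc2c(c1)O[C@H](c1ccc(O[Si](C)(C)C(C)(C)C)c(O[Si](C)(C)C(C)(C)C)c1)[C@@H](O)[C@@H]2c1cc2C=CC(c3ccc(O[Si](C)(C)C(C)(C)C)c(O[Si](C)(C)C(C)(C)C)c3)Oc2cc1O
F2 | step 4 | 2-bromo-5-(tert-butyldimethylsilyloxy)phenol | Oc1cc(O[Si](C)(C)C(C)(C)C)ccc1Br
F3 | step 4 | 1-bromo-2-(1-ethoxyethoxy)-4-(tert-butyldimethylsilyloxy)benzene | CCOC(C)Oc1cc(O[Si](C)(C)C(C)(C)C)ccc1Br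
F4 | step 4 | (S)-[2-(1-ethoxyethoxy)-4-(TBSO)phenyl]{(2S,3S)-3-[3,4-bis(TBSO)phenyl]oxiran-2-yl}methanol | CCOC(C)Oc1cc(O[Si](C)(C)C(C)(C)C)ccc1[C@H](O)[C@@H]1O[C@H]1c1ccc(O[Si](C)(C)C(C)(C)C)c(O[Si](C)(C)C(C)(C)C)c1
F5 | step 3 | (E)-3-[3,4-bis(TBSO)phenyl]prop-2-en-1-ol | OC/C=C/c1ccc(O[Si](C)(C)C(C)(C)C)c(O[Si](C)(C)C(C)(C)C)c1
F6 | step 3 | (2S,3S)-{3-[3,4-bis(TBSO)phenyl]oxiran-2-yl}methanol | OC[C@@H]1O[C@H]1c1ccc(O[Si](C)(C)C(C)(C)C)c(O[Si](C)(C)C(C)(C)C)c1
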